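Rings compete with links.

    Z + D → Z.D (k1 = 0.58 M⁻¹ s⁻¹)
    D ⇌ G (K2 = 0.55, k2 = 0.0033 s⁻¹)
    Z + D → Q, rate k3*[Z] as long as [D] is above zero (k3 = 0.048 s⁻¹)

| setting | eta | gamma | delta | beta |
|---|---|---|---|---|
| Z | 28 mM | 28 mM (fed, over 24.0 min) | 28 mM | 28 mM |
| D | 27.4 mM (fed, over 24.0 min) | 27.4 mM | 27.4 mM | 27.4 mM |
| time | 30 min | 30 min |  | 30 min |
| remark | a stirred flask in which D is dosed at a steady rate over 24.0 min without added volume, worked up at 30 min | a stirred flask in which Z is dosed at a steady rate over 24.0 min without added volume, worked up at 30 min | one stirred flow tank at steady state, fed with the mixture as stated, mean residence time 30 min | a closed flask charged with all of it at once and left for 30 min |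

* the set-up with the highest amount of Z.D at the outlet or at the end, in percent of the Z put in ("none" if the first two lie within 2 percentage points) (eta / gamma / delta / beta / none)
* amount of Z.D at the outlet or at the end, in percent of the Z put in, eta
* amount of Z.D at the outlet or at the end, in percent of the Z put in, gamma
* amount of Z.D at the outlet or at the end, in percent of the Z put in, delta
* amount of Z.D at the outlet or at the end, in percent of the Z put in, beta

Z that reacts with D goes either to Z.D or to Q. The link rate carries Z and D, the ring rate carries Z, so Z cancels from their ratio. We call the ring constant over the link constant the break-even level of D, 82.8 mM, a selectivity factor: the share of reacting Z that becomes Z.D is D/(a + D), a saturation hyperbola in D. The charge of D, 27.4 mM, lies below it, so Q is the large product and we reckon Z.D as the correction, summing this share over the D consumed.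

In beta, the sum from the full charge down to zero gives 3.73 mM, or 13.3 % of the Z. At the start, the exchange with G takes 6.73 % of what the ring step takes, so we hold this slightly high.

In gamma, D and G relax with a half-life of 1.24 min, much shorter than the feed of 24.0 min. We therefore take free D as 64.5 % of their pool, and the same sum gives 2.57 mM, or 9.17 %.

In eta and delta, D enters at 1.14 mM min⁻¹ and 0.913 mM min⁻¹. The ring step on the 0.600 mM of Z in excess takes 1.73 mM min⁻¹, more than either feed brings, so we expect D near zero, and the share with it. We choose beta, whose sum is larger than that of gamma.

The forecast gave beta, with 12.5 % for beta, 9.1 % for gamma, and 0.05 % and 0.05 % for eta and delta, since “excess Z consumes D as it arrives”.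

The simulation gives beta as best: 12.7 % for beta, 9.02 % for gamma, 0 % for eta and 0.00681 % for delta. Our beta stands 0.61 percentage points above the flask, on the side we expected.

Beta has come to rest. D is under 2.00 % of its charge by 0.805 min, where the share is 0.657 %. Z.D stands at 12.7 % at 15.0 min, and ten times the asked time gives 12.7 %. Eta rests too: at the end of its feed, 24.0 min, D is 0.0179 % of its own charge, a share of 0.00592 %, and Z.D at 300 min is 0 %.

The constants were chosen freely; the result is computed.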